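## Retrosynthetic overview

- **Numbering and enabling feature.** C1 is the quaternary carbinol, C7 its CH2OBz carbon, C2 (next to C1) and C5 the ring CH–OBz carbons, C3=C4 the alkene and C6 the CH–OH carbon. The strategy rests on the C2(O)–C3=C4–C5(O) segment of the cyclohexene ring with its two oxygens cis. This segment is the retron of an E,E-1,4-diacyloxybutadiene, and C1(C7)–C6 is an acrolein unit.
- **Late stage.** 12 ⇒ oxirane 11 (water enters at C6 with inversion, giving the trans C1/C6 diol) ⇒ epoxy alcohol 8 (acetate/benzoate exchange) ⇒ dienyl alcohol 7 (C7–OH-directed epoxidation of C1=C6 on the ester-free face).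
- **Ring construction.** 7 ⇒ bromo aldehyde 5 (loss of HBr across C1–C6, then 1,2-reduction) ⇒ diene 4 + 2-bromoacrolein 3 by a catalytic enantioselective [4+2] cycloaddition that forms C1–C2 and C5–C6.
- **Ring order.** The cyclohexene ring is formed in step 2. The oxirane of step 4 is a transient second ring and is opened in step 7.
- **Stereochemical caveat.** Endo and exo adducts formed on one dienophile face carry mirror-image C2/C5 pairs, so only the endo adduct is taken through the step that flattens C1.

Key step: step 2

Assumption: on the (S)-catalyst the open face of bound 3 is taken to be the Re face at its α-carbon (formyl C–H···O binding model), which with endo addition gives (1R,2R,5R)-5; should the major adduct prove antipodal at C2/C5, the (R)-catalyst is used instead.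

Faces are described with the ring drawn so that C1→C6 runs clockwise. "Upper" is the face towards the viewer.

## Route

Step 1
Reactants: 1 acrolein
Product: 3 2-bromoacrolein, via 2,3-dibromopropanal 2 (not isolated)
Conditions: Br2 (1.0 equiv), CH2Cl2, −78 → 0 °C; then Et3N (1.05 equiv), −78 → 0 °C; short-path distillation, used fresh
Reagents that add atoms: bromine, BrBr
Why: Electrophilic bromine addition to the C=C bond followed by E1cB dehydrobromination, in which the acidic α-hydrogen is removed and the β-bromide leaves, gives the 2-bromo enal and creates no stereocentre.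

Step 2
Reactants: 3 2-bromoacrolein; 4 (1E,3E)-buta-1,3-diene-1,4-diyl diacetate
Product: 5 (1R,2R,5R)-2,5-diacetoxy-1-bromocyclohex-3-ene-1-carbaldehyde (formyl group and both acetoxy groups on the lower face; bromine on the upper face)
Conditions: 3 (1.5 equiv), (S)-3,3-diphenyl-1-(o-tolyl)tetrahydro-1H,3H-pyrrolo[1,2-c][1,3,2]oxazaborole (20 mol %) + HN(SO2CF3)2 (18 mol %), CH2Cl2, −78 → −20 °C; Et3N quench; chromatography or crystallisation to remove the exo isomer
Reagents that add atoms: none
Why: The N-protonated oxazaborolidine binds the formyl oxygen of s-trans 3 at boron (backed by a formyl C–H···O contact), the neighbouring phenyl group of the CPh2 unit covers one face of the C=C bond, and s-cis 4 adds to the open face in a concerted but asynchronous [4+2] cycloaddition; this is the known oxazaborolidinium-catalysed enantioselective Diels–Alder reaction of 2-bromoacrolein, applied here to a less electron-rich diene. The cyclohexene ring is closed in this intermolecular suprafacial–suprafacial [4+2] mode, C1–C2 and C5–C6 being formed in one event. C2 and C5 come out cis because both acetoxy groups are outward substituents of the E,E-diene, C1 is set by the dienophile face that the catalyst leaves open, and the sense of the C2/C5 pair relative to C1 is set by the formyl-endo orientation that acyclic 1-oxygenated dienes adopt towards 2-substituted acroleins. Regiochemistry is not an issue because 4 is symmetric. The step needs face selectivity and endo selectivity together, because an exo adduct formed on the same face keeps C1 but carries the mirror-image C2/C5 pair and would end as the antipode once C1 is flattened; the two adducts are diastereomers, so the exo isomer is removed at this stage. Triflimide activation is chosen because this catalyst stays intact up to about 0 °C, the range the deactivated diene is expected to need, and the slight deficit of acid keeps free HN(SO2CF3)2 away from the acid-labile dienyl esters.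

Step 3
Reactants: 5 (1R,2R,5R)-2,5-diacetoxy-1-bromocyclohex-3-ene-1-carbaldehyde
Product: 7 [(3S,6R)-3,6-diacetoxycyclohexa-1,4-dien-1-yl]methanol (both acetoxy groups on the lower face), via dienal 6 (not isolated)
Conditions: DBU (1.0 equiv), CH2Cl2, −40 °C; then MeOH, CeCl3·7H2O (1.1 equiv), NaBH4 (1.0 equiv), −78 °C; pH 7 buffer work-up; Et3N-deactivated silica or used crude
Reagents that add atoms: none
Why: E2 dehydrobromination followed by Luche 1,2-reduction: in 5 the C2 hydrogen is cis to bromine, so the only ring hydrogen that can stand antiperiplanar to the C1–Br bond sits on C6 and the C1=C6 enal 6 results (C1 is flattened, C2 and C5 are untouched), and the immediate CeCl3-assisted borohydride reduction at −78 °C removes the formyl group that makes H-5 acidic before loss of acetic acid can aromatise the ring.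

Step 4
Reactants: 7 [(3S,6R)-3,6-diacetoxycyclohexa-1,4-dien-1-yl]methanol
Product: 8 [(1S,2R,5S,6R)-2,5-diacetoxy-7-oxabicyclo[4.1.0]hept-3-en-1-yl]methanol (oxirane oxygen on the upper face, anti to both acetoxy groups)
Conditions: VO(acac)2 (3 mol %), t-BuOOH (1.2 equiv, decane), CH2Cl2, 0 °C
Reagents that add atoms: tert-butyl hydroperoxide, CC(C)(C)OO
Why: Vanadium-catalysed hydroxyl-directed epoxidation: only C1=C6 carries a free allylic hydroxyl, so C3=C4 is left alone, and because both acetoxy groups project from the lower face of the nearly flat cyclohexa-1,4-diene the C7-bound vanadium peroxide delivers oxygen to the upper face, which sets C1 and C6 anti to the esters.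

Step 5
Reactants: 8 [(1S,2R,5S,6R)-2,5-diacetoxy-7-oxabicyclo[4.1.0]hept-3-en-1-yl]methanol
Product: 9 (1S,2R,5S,6R)-1-(hydroxymethyl)-7-oxabicyclo[4.1.0]hept-3-ene-2,5-diol
Conditions: NH3 (7 M in MeOH), 0 °C; evaporation
Reagents that add atoms: none
Why: Ammonolysis of the two acetates: ammonia in methanol cleaves the esters while keeping the alkoxide concentration too low for Payne migration of the oxirane towards the trans-disposed C2 and C5 hydroxyls or the C7 hydroxyl, and no stereocentre is touched.

Step 6
Reactants: 9 (1S,2R,5S,6R)-1-(hydroxymethyl)-7-oxabicyclo[4.1.0]hept-3-ene-2,5-diol; 10 benzoyl chloride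
Product: 11 [(1S,2R,5S,6R)-2,5-bis(benzoyloxy)-7-oxabicyclo[4.1.0]hept-3-en-1-yl]methyl benzoate
Conditions: BzCl (3.6 equiv), pyridine, DMAP (cat.), CH2Cl2, 0 °C → rt
Reagents that add atoms: benzoyl chloride (10), O=C(Cl)c1ccccc1
Why: DMAP-catalysed O-acylation in pyridine esterifies the primary and the two allylic secondary hydroxyls, while C1–O and C6–O stay masked in the oxirane, which later leaves exactly these two positions free.

Step 7
Reactants: 11 [(1S,2R,5S,6R)-2,5-bis(benzoyloxy)-7-oxabicyclo[4.1.0]hept-3-en-1-yl]methyl benzoate
Product: 12 [(1R,2R,5S,6S)-2,5-bis(benzoyloxy)-1,6-dihydroxycyclohex-3-en-1-yl]methyl benzoate (target)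
Conditions: aq. HClO4 (about 0.2 M overall), THF–H2O 3:1, 0 → 25 °C; NaHCO3 quench
Reagents that add atoms: water, O
Why: Acid-catalysed SN2-type epoxide hydrolysis: C1 is fully substituted and its cationic character is damped by the acyloxy-bearing carbons C7 and C2 on either side, so in a water-rich medium the nucleophile (water directly, or after assistance by the C5 benzoate that lies antiperiplanar to the C6–O bond) should enter at secondary C6 from the lower face with inversion, which keeps the C1–O bond on the upper face, places the C6 hydroxyl cis to the C5 benzoate and trans to the C1 hydroxyl, and leaves the benzoates on the three least crowded oxygens.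

## Compound list

1 | acrolein | C=CC=O | starting material
2 | 2,3-dibromopropanal (racemic) | O=CC(Br)CBr | intermediate
3 | 2-bromoacrolein | C=C(Br)C=O | intermediate
4 | (1E,3E)-buta-1,3-diene-1,4-diyl diacetate | CC(=O)O/C=C/C=C/OC(C)=O | starting material
5 | (1R,2R,5R)-2,5-diacetoxy-1-bromocyclohex-3-ene-1-carbaldehyde | O=C[C@]1(Br)[C@H](OC(C)=O)C=C[C@H](OC(C)=O)C1 | intermediate
6 | (3S,6R)-3,6-diacetoxycyclohexa-1,4-diene-1-carbaldehyde | O=CC1=C[C@@H](OC(C)=O)C=C[C@H]1OC(C)=O | intermediate
7 | [(3S,6R)-3,6-diacetoxycyclohexa-1,4-dien-1-yl]methanol | OCC1=C[C@@H](OC(C)=O)C=C[C@H]1OC(C)=O | intermediate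
8 | [(1S,2R,5S,6R)-2,5-diacetoxy-7-oxabicyclo[4.1.0]hept-3-en-1-yl]methanol | OC[C@@]12O[C@@H]1[C@@H](OC(C)=O)C=C[C@H]2OC(C)=O | intermediate
9 | (1S,2R,5S,6R)-1-(hydroxymethyl)-7-oxabicyclo[4.1.0]hept-3-ene-2,5-diol | OC[C@@]12O[C@@H]1[C@@H](O)C=C[C@H]2O | intermediate
10 | benzoyl chloride | O=C(Cl)c1ccccc1 | starting material
11 | [(1S,2R,5S,6R)-2,5-bis(benzoyloxy)-7-oxabicyclo[4.1.0]hept-3-en-1-yl]methyl benzoate | O=C(OC[C@@]12O[C@@H]1[C@@H](OC(=O)c3ccccc3)C=C[C@H]2OC(=O)c3ccccc3)c3ccccc3 | intermediate
12 | [(1R,2R,5S,6S)-2,5-bis(benzoyloxy)-1,6-dihydroxycyclohex-3-en-1-yl]methyl benzoate | O=C(OC[C@]1(O)[C@H](OC(=O)c2ccccc2)C=C[C@H](OC(=O)c2ccccc2)[C@@H]1O)c1ccccc1 | target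

Total step count: 7. Longest linear sequence: 7 steps (1 → 12).

## Steps most likely to fail

**1. Step 3.**
- *Risk.* As soon as the enal forms, the base can remove the vinylogously acidic H-5, and loss of the C2 acetate then aromatises the ring. This may keep pace with or overtake the E2 elimination of the tertiary bromide in the cold.
- *Fallback.* Base is taken out of the sequence. Setting out from 4, the oxazaborolidinium catalyst of step 2 is used with propynal F1 in place of 3. Enantioselective Diels–Alder reactions of acetylenic aldehydes under chiral boron Lewis acids are known.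
- *Return to the route.* The cycloadduct is dienal 6 itself, formed under acidic conditions in which the formyl group disfavours ionisation of the esters. It is reduced in the same flask under the Luche conditions, so the route is rejoined at 6 and then 7. The catalyst antipode is fixed by a small-scale test.

**2. Step 7.**
- *Risk.* The oxirane may open at the wrong carbon, because the C7 and C2 benzoates can both reach the backside of C1. Benzoyl migration through a C5/C6 benzoxonium ion is a second hazard. Anhydrous Lewis acids would favour both and are avoided.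
- *Fallback.* The same trans diol is reached from the diastereomeric oxirane by opening at the other carbon.
  - Setting out from 7, K2CO3 in MeOH gives (1R,4S)-2-(hydroxymethyl)cyclohexa-2,5-diene-1,4-diol F2.
  - NaHCO3-buffered mCPBA, steered by hydrogen bonding to the two ring hydroxyls (Henbest-type direction), gives (1R,2R,5S,6S)-1-(hydroxymethyl)-7-oxabicyclo[4.1.0]hept-3-ene-2,5-diol F3, with the oxirane on the lower face.
  - BzCl in pyridine gives the lower-face epoxy tribenzoate F4.
- *Why the regiochemistry improves.* In F4 the ring benzoates are cis to the oxirane and cannot reach its backside. Tertiary C1 is the inherently preferred site under acid, and the only possible participation (C7 benzoate at C1, from the upper face) leads to the same result.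
- *Return to the route.* Aqueous acid puts the C1 hydroxyl on the upper face, keeps the C6–O bond on the lower face, and rejoins the route at 12.

**3. Step 2.**
- *Risk.* The cycloaddition of the electron-poorer diene may be sluggish, the catalyst may be sequestered by the ester carbonyls, and the dienyl esters may break down under acid. Insufficient face or endo selectivity would erode the enantiomeric purity after step 3.
- *Fallback.* Asymmetric induction is moved from the cycloaddition to the epoxidation.
  - Setting out from 3 and 4, thermal cycloaddition (toluene, BHT, 60–80 °C) gives the racemic adduct F5.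
  - The operations of step 3 lead through the racemic dienal F6 to the racemic dienyl alcohol F7.
  - Katsuki–Sharpless epoxidation follows, with Ti(OiPr)4, D-(−)-diisopropyl tartrate, t-BuOOH (0.5 equiv), 4 Å sieves, CH2Cl2, −20 °C. This tartrate is the antipode of the ligand that gives (2S,3S)-epoxides from simple E-allylic alcohols, and the choice is to be confirmed on a small scale.
- *Return to the route.* For 7 the reagent's preferred face coincides with the ester-free face. For its mirror image the two preferences oppose each other. The matched enantiomer is therefore converted into 8, where the route is rejoined, and the unreacted antipodal dienyl alcohol F8 is separated.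

## Further compounds

F1 | step 3 | propynal | C#CC=O
F2 | step 7 | (1R,4S)-2-(hydroxymethyl)cyclohexa-2,5-diene-1,4-diol | OCC1=C[C@@H](O)C=C[C@H]1O
F3 | step 7 | (1R,2R,5S,6S)-1-(hydroxymethyl)-7-oxabicyclo[4.1.0]hept-3-ene-2,5-diol | OC[C@]12O[C@H]1[C@@H](O)C=C[C@H]2O
F4 | step 7 | [(1R,2R,5S,6S)-2,5-bis(benzoyloxy)-7-oxabicyclo[4.1.0]hept-3-en-1-yl]methyl benzoate | O=C(OC[C@]12O[C@H]1[C@@H](OC(=O)c3ccccc3)C=C[C@H]2OC(=O)c3ccccc3)c3ccccc3
F5 | step 2 | racemic 2,5-diacetoxy-1-bromocyclohex-3-ene-1-carbaldehyde (5 and its antipode, 1:1) | O=C[C@]1(Br)[C@H](OC(C)=O)C=C[C@H](OC(C)=O)C1.O=C[C@@]1(Br)[C@@H](OC(C)=O)C=C[C@@H](OC(C)=O)C1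
F6 | step 2 | racemic cis-3,6-diacetoxycyclohexa-1,4-diene-1-carbaldehyde (6 and its antipode, 1:1) | O=CC1=C[C@@H](OC(C)=O)C=C[C@H]1OC(C)=O.O=CC1=C[C@H](OC(C)=O)C=C[C@@H]1OC(C)=O
F7 | step 2 | racemic (cis-3,6-diacetoxycyclohexa-1,4-dien-1-yl)methanol (7 and its antipode, 1:1) | OCC1=C[C@@H](OC(C)=O)C=C[C@H]1OC(C)=O.OCC1=C[C@H](OC(C)=O)C=C[C@@H]1OC(C)=O
F8 | step 2 | [(3R,6S)-3,6-diacetoxycyclohexa-1,4-dien-1-yl]methanol | OCC1=C[C@H](OC(C)=O)C=C[C@@H]1OC(C)=O
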